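## The problem

Target 53 (C25H35NO6) is pentacyclic. Its atoms are labelled here as: C1 ester carbonyl; C2 ester-bearing methine; C3 cyclopentane CH2; C4 quaternary lactam α-carbon; C5 lactam carbonyl; C6 piperidinone NCH2; C7 piperidinone methine; C8 and C9 the CH2–CH2 from C7 to the alkene; C10=C11 the tetrasubstituted alkene (C11 on C4); C12 ring-fusion methine; C13 and C14 the cyclopentene CH2 groups (C13 next to C12); C15 the quaternary carbon bearing C16H2OAc; C17 and C18 CH2–CH2; C19 carbinol; C20 methyl-bearing methine (methyl C21); C22 the second NCH2. The piperidinone (N, C5, C4, C15, C7, C6) is bridged from N to C15 by C22–C20–C19–C18–C17 into a nine-membered ring. It is fused to a cycloheptene (C4, C11, C10, C9, C8, C7, C15), which shares C10=C11 with a cyclopentene (C10–C14) and C4–C11 with a cyclopentane (C2, C3, C4, C11, C12). Of the seven stereocentres (C2, C4, C7, C12, C15, C19, C20), C4 and C15 are adjacent quaternary carbons whose exocyclic groups are all CH2- or carbonyl-type, so only a ring can relay configuration between them. C7 can direct C15 (trans addition), C15 can fix C4 through a cis ring fusion, the C4 substituents can steer protonation at C12, and the convex face of the finished cyclopentane can set C2; the syn C19/C20 pair is remote and needs its own absolute control. The C16 acetate cannot meet ester enolates or alkoxides, the C2 ester sits on the concave face and is epimerisable, the C10=C11 alkene can slip into conjugation while C13 is a ketone, and C3 is neopentyl and so closed to SN2 chemistry. The enabling feature is that cyclopentene and cycloheptene share C10=C11 while C11 and C9 are linked through the four-atom span C4–C15–C7–C8, so an alkyne on C4 and an allene on C8 can be joined with CO in one [2+2+1] event.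

## Retrosynthesis

**53 ⇐ 52 ⇐ 51 ⇐ 50.** The C19 silyl ether is removed last and the C16 acetate is put on just before, because every earlier C–C bond formation at C2 uses strong base. The C2 stereocentre is traced to hydrogenation of the cyclopentene ester 50 from its convex face, which at the same time frees C16–OH from a benzyl ether. The forward step must spare the tetrasubstituted C10=C11 bond.

**50 ⇐ 47.** The C2–C3 bond is cut as an aldol condensation of the C1/C2 ester onto the C3 aldehyde of 47. This is preferred to displacement at C3, which is neopentyl, and to a ring-closing alkylation, which would have to set C2 in a transition state expected to turn the ester away from C13, the wrong way. The precursor lacks one ring and two stereocentres.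

**47 ⇐ 46 ⇐ 45 ⇐ 43 ⇐ 41.** Only oxidation levels change. The C3 aldehyde comes from the silyl ether in 45. The C13 methylene comes from a ketone by way of tosylhydrazone 43, since a C13 alcohol would lactonise onto C1. The C12–H stereocentre and the C10=C11 position come from dienone 41 by hydride addition at C9 and kinetic protonation at C12.

**41 ⇐ 39 + 40.** The key cut removes C10–C11, C12–C13 and C13–C14 at once, opening both carbocycles to the allene-yne 39 and carbon monoxide 40. No other single cut removes two rings, and it leaves the C13 ketone as the handle for C12. The forward reaction must use the distal allene double bond.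

**39 ⇐ 37 ⇐ 36 ⇐ 35 ⇐ 34 ⇐ 32 ⇐ 30 ⇐ 29.** The unsaturated arms are made late from carbonyl groups. The ester arm comes from terminal alkyne 37 and methyl diazoacetate 38. The C4 alkyne comes from the lactone carbonyl C11 of 34 through lactol 35 and alcohol 36. The allene comes from alkyne 32, aldehyde 30 and alcohol 29. The allene is finished before the second alkyne appears so that two terminal alkynes never coexist, and the base-sensitive 3-alkynoate is made last.

**29 ⇐ 28 ⇐ 27.** The nine-membered ring is cut at C17–C18 (ring-closing metathesis of diene 27, then hydrogenation). This is done before any alkyne exists, and the hydrogenation also unmasks C9–OH.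

**27 ⇐ 26 ⇐ 22.** The quaternary pair is traced to the flat butenolide-fused lactam 22. Vinyl adds to C15 anti to the C7 side chain, and reversible hydroxymethylation at C4 gives the cis-fused lactone–lactam. The lactone is at once the latent alkyne carbon C11 and the protecting group for C16–O.

**22 ⇐ 19 ⇐ 18 ⇐ 17 ⇐ 15 + 16.** The C15–C16 bond and the lactone come from Stille hydroxymethylation of triflate 19. The C4–C15 bond comes from Dieckmann closure of malonamide 17, made from amine 15 and methyl malonyl chloride 16.

**15 ⇐ 5 + 13.** The N–C22 bond is cut by reductive amination. Aldehyde 5 (C18–C22, syn C19/C20) comes from a thiazolidinethione aldol of 1 with acrolein 2. Amino ester 13 (C6–C9, C15) comes from aminomethylation of imide 9, made from 6 and 7, with carbamate 10. Both use cheap (S)-phenylalaninol-derived auxiliaries.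

## Roads not taken

**Alternative 1:** The cut is the C4–C15 bond itself. The silyl ketene acetal of the eleven-membered allylic lactone A2 would undergo a ring-contracting Ireland–Claisen rearrangement to the cycloheptene acid A1, with the C5 carboxyl on C4 and the C17=C18 vinyl on C15.

- Merit: one stereospecific pericyclic step makes both quaternary centres, where the chosen plan needs a conjugate addition plus an equilibrating aldol. At this point the alternative is the more elegant.
- Weakness: the outcome depends on the geometry of a tetrasubstituted ketene acetal inside a medium ring (chair or boat is not predictable) and on a defined trisubstituted ring alkene. A2 is also a β,γ-unsaturated ester that can enolise towards the cyclopentene.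
- After A1 everything else is still missing: nitrogen, both N–C bonds, the nine-membered ring, the cyclopentane, and C12, which in A1 is an unfunctionalised allylic CH2.
- The chosen plan sets against this a C13 ketone that makes C12 addressable, and a nitrogen scaffold that is in place from the start.

**Alternative 2:** The cut is N–C6 and C6–C7, with C6 supplied by formaldehyde. The secondary amide A4 would give an N-acyliminium ion under CF3CO2H that is captured by the C7=C8 alkene, giving the tetracyclic lactam A3 after proton loss.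

- Merit: this is more convergent at nitrogen than the chosen plan, and A3 already holds C2, C12 and the ester.
- Weakness: the difficulty moves into A4, a carbocycle that must carry both quaternary centres, C2 and C12 with no lactam to template them.
- The electron-rich C10=C11 bond sits one atom from the amide carbon and can compete for the cation through a five-membered closure. Strong acid meets an acetate, two silyl ethers and a tetrasubstituted alkene.
- The diene left in A3 needs a selective reduction, and the nine-membered ring would still have to be closed at C18–C19 while creating the C19 stereocentre.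
- The chosen plan is longer at the start but uses the piperidinone as the stereochemical template throughout.

**Alternative 3:** The cut is C3–C4. Li in NH3 would turn the benzoate ring of the chloride A6 into a dienolate that alkylates at the ipso carbon, giving the tricyclic diene A5.

- Merit: one step from a cheap arene makes C4 with its carboxyl and the cyclopentane, with C12 and the C2 substituent already related. For that ring it is clearly shorter than the four closing steps used here.
- Weakness: as drawn, A5 is a 6-6-5 carbocycle. The ring through C4 has six members where seven are needed, and the ring through C12 has six where five are needed, so one ring expansion and one contraction would follow.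
- C15 would have to be made quaternary next to C4 from an unactivated alkene, and absolute control would need an auxiliary or a resolution.
- The chosen plan pays with a long linear sequence but never has to edit ring sizes.

Key step: step 24

Remark on the chemistry: reagents 10, 20, 31 and 38 are treated as purchasable; each is otherwise one routine step from a catalogue compound.

## Steps

Step 1
Reactants: 1 (S)-4-benzyl-3-propanoyl-1,3-thiazolidine-2-thione; 2 acrolein
Product: 3 (S)-4-benzyl-3-[(2S,3R)-3-hydroxy-2-methylpent-4-enoyl]-1,3-thiazolidine-2-thione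
Conditions: TiCl4 (1.05 equiv), i-Pr2NEt (1.1 equiv), N-methylpyrrolidinone (1 equiv), CH2Cl2, 0 °C; then 2, −78 to 0 °C
Reagents that add atoms: none
Why: Titanium-mediated thiazolidinethione aldol in its non-chelated (Evans-syn) mode: the Z-enolate adds through a Zimmerman–Traxler chair on the face away from the benzyl group, setting C20 and C19 as the syn pair. Acrolein reacts only 1,2 under these conditions.

Step 2
Reactants: 3
Product: 4 (S)-4-benzyl-3-[(2S,3R)-3-(tert-butyldimethylsilyloxy)-2-methylpent-4-enoyl]-1,3-thiazolidine-2-thione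
Conditions: TBSOTf, 2,6-lutidine, CH2Cl2, 0 °C
Reagents that add atoms: tert-butyldimethylsilyl triflate, CC(C)(C)[Si](C)(C)OS(=O)(=O)C(F)(F)F
Why: Silylation of a hindered secondary alcohol with the silyl triflate and a non-nucleophilic base; no retro-aldol at 0 °C.

Step 3
Reactants: 4
Product: 5 (2S,3R)-3-(tert-butyldimethylsilyloxy)-2-methylpent-4-enal
Conditions: i-Bu2AlH (1.1 equiv), CH2Cl2, −78 °C
Reagents that add atoms: none
Why: N-Acyl thiazolidinethiones are reduced by i-Bu2AlH only to the aldehyde, because the tetrahedral aluminate is stable at −78 °C; the auxiliary is released and C20 is not epimerised in the cold.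

Step 4
Reactants: 6 4-(benzyloxy)butanoic acid; 7 (S)-4-benzyloxazolidin-2-one
Product: 9 (S)-4-benzyl-3-[4-(benzyloxy)butanoyl]oxazolidin-2-one, via mixed pivalic anhydride 8 (not isolated)
Conditions: t-BuCOCl, Et3N, THF, −20 °C; then 7, LiCl, rt
Reagents that add atoms: none
Why: Standard N-acylation of the oxazolidinone through the mixed pivalic anhydride; the lithium-coordinated oxazolidinone attacks the less hindered acyl group.

Step 5
Reactants: 9; 10 benzyl N-(methoxymethyl)carbamate
Product: 11 (S)-4-benzyl-3-[(R)-4-(benzyloxy)-2-{[(benzyloxycarbonyl)amino]methyl}butanoyl]oxazolidin-2-one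
Conditions: TiCl4 (2.1 equiv in two portions), i-Pr2NEt (1.1 equiv), CH2Cl2, 0 °C; then 10, 0 °C
Reagents that add atoms: none
Why: The chlorotitanium Z-enolate of the imide adds to the N-acyliminium ion released from 10 by TiCl4 on the face opposite the benzyl group (Mannich-type aminomethylation of an Evans enolate). This sets C7.

Step 6
Reactants: 11
Product: 12 methyl (R)-4-(benzyloxy)-2-{[(benzyloxycarbonyl)amino]methyl}butanoate
Conditions: NaOMe (0.3 equiv), MeOH, 0 °C
Reagents that add atoms: methanol, CO
Why: Methoxide-catalysed methanolysis at the exocyclic imide carbonyl; the oxazolidinone is a good leaving group, so the reaction is fast at 0 °C, where the ester α-hydrogen does not exchange.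

Step 7
Reactants: 12
Product: 13 methyl (R)-2-(aminomethyl)-4-(benzyloxy)butanoate
Conditions: H2 (1 atm), Pd/C, pyridine (0.5 equiv), MeOH, rt
Reagents that add atoms: none
Why: Hydrogenolysis of the benzyl carbamate; the pyridine additive poisons the palladium surface towards benzyl ether cleavage, so the C9 benzyl ether is kept.

Step 8
Reactants: 5; 13
Product: 15 methyl (R)-4-(benzyloxy)-2-({[(2R,3R)-3-(tert-butyldimethylsilyloxy)-2-methylpent-4-en-1-yl]amino}methyl)butanoate, via imine 14 (not isolated)
Conditions: NaBH(OAc)3, AcOH (1 equiv), ClCH2CH2Cl, 0 °C to rt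
Reagents that add atoms: none
Why: Reductive amination: the acetoxyborohydride reduces the iminium ion faster than the aldehyde. The cold, weakly acidic medium avoids epimerisation at C20 and β-elimination of the silyloxy group.

Step 9
Reactants: 15; 16 methyl 3-chloro-3-oxopropanoate
Product: 17 methyl (R)-4-(benzyloxy)-2-({(3-methoxy-3-oxopropanoyl)[(2R,3R)-3-(tert-butyldimethylsilyloxy)-2-methylpent-4-en-1-yl]amino}methyl)butanoate
Conditions: Et3N, CH2Cl2, 0 °C
Reagents that add atoms: none
Why: N-Acylation of the secondary amine by the acid chloride; the two methyl esters are inert.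

Step 10
Reactants: 17
Product: 18 methyl (5R)-5-[2-(benzyloxy)ethyl]-4-hydroxy-2-oxo-1-[(2R,3R)-3-(tert-butyldimethylsilyloxy)-2-methylpent-4-en-1-yl]-1,2,5,6-tetrahydropyridine-3-carboxylate (enol form)
Conditions: NaOMe (1.5 equiv), MeOH, rt; then aq. HCl
Reagents that add atoms: none
Why: Dieckmann condensation: the malonamide carbanion attacks the C15 methyl ester (6-exo-trig) and the tricarbonyl product leaves the equilibrium as its enolate. C7–H is about ten pKa units less acidic than the malonamide CH2 and is not exchanged at room temperature.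

Step 11
Reactants: 18
Product: 19 methyl (5R)-5-[2-(benzyloxy)ethyl]-2-oxo-1-[(2R,3R)-3-(tert-butyldimethylsilyloxy)-2-methylpent-4-en-1-yl]-4-(trifluoromethylsulfonyloxy)-1,2,5,6-tetrahydropyridine-3-carboxylate
Conditions: Tf2O, i-Pr2NEt, CH2Cl2, −78 °C
Reagents that add atoms: triflic anhydride, O=S(=O)(OS(=O)(=O)C(F)(F)F)C(F)(F)F
Why: O-Sulfonylation of the enol of a cyclic β-keto ester; the hindered base and low temperature prevent γ-deprotonation at C7.

Step 12
Reactants: 19; 20 (tributylstannyl)methanol
Product: 22 (7S)-7-[2-(benzyloxy)ethyl]-5-[(2R,3R)-3-(tert-butyldimethylsilyloxy)-2-methylpent-4-en-1-yl]-6,7-dihydrofuro[3,4-c]pyridine-3,4(1H,5H)-dione, via hydroxymethyl ester 21 (not isolated)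
Conditions: Pd(PPh3)4 (10 mol%), LiCl (3 equiv), 1,4-dioxane, 90 °C
Reagents that add atoms: none
Why: Stille coupling of the electron-poor enol triflate with the hydroxymethyl stannane, whose α-oxygenated group transfers in preference to butyl. The new CH2OH is cis to the ester across the ring alkene and lactonises to the butenolide.

Step 13
Reactants: 22; 23 vinylmagnesium bromide; 24 formaldehyde
Product: 26 cis-fused lactone–lactam with vinyl on C15 (trans to the C7 side chain) and hydroxymethyl C3 on C4 (cis to vinyl); C4, C7 and C15 as in 53, via vinyl adduct 25 (not isolated)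
Conditions: CuBr·SMe2 (20 mol%), THF, −78 °C; then 37% aq. CH2O, Et3N, 0 °C to rt
Reagents that add atoms: none
Why: Copper-catalysed conjugate addition to the doubly activated alkene (alkylidene-malonate type) occurs anti to the C7 side chain and sets C15. The lactone–lactam is then hydroxymethylated at C4 by a reversible base-mediated aldol reaction with formaldehyde. Under equilibration the cis-fused bicycle should prevail, placing C3 cis to vinyl and the lactone carbonyl C11 cis to C16.

Step 14
Reactants: 26
Product: 27 C3 tert-butyldimethylsilyl ether of 26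
Conditions: TBSCl, imidazole, DMF, rt
Reagents that add atoms: tert-butyldimethylsilyl chloride, CC(C)(C)[Si](C)(C)Cl
Why: Silylation of the primary alcohol under weakly basic conditions that do not trigger retro-aldol loss of formaldehyde.

Step 15
Reactants: 27
Product: 28 bridged lactam–lactone with the nine-membered ring closed as the (Z)-C17=C18 alkene (C3–OTBS, C9–OBn, C19–OTBS)
Conditions: second-generation Grubbs catalyst (10 mol%), CH2Cl2 (0.001 M), 40 °C
Reagents that add atoms: none
Why: Ring-closing metathesis of the two terminal alkenes; the piperidinone holds the C15 vinyl group axial, and high dilution with loss of ethylene favours the bridged (Z)-cycloalkene over oligomers.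

Step 16
Reactants: 28
Product: 29 saturated bridged lactam–lactone with free C9–OH
Conditions: H2 (1 atm), Pd/C, EtOAc, rt
Reagents that add atoms: none
Why: Hydrogenation of the cis-disubstituted ring alkene and hydrogenolysis of the C9 benzyl ether on the same catalyst, done before any alkyne is present.

Step 17
Reactants: 29
Product: 30 C9 aldehyde
Conditions: Dess–Martin periodinane, NaHCO3, CH2Cl2, rt
Reagents that add atoms: none
Why: Buffered hypervalent-iodine oxidation of the primary alcohol; no stereocentre is α to the new aldehyde.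

Step 18
Reactants: 30; 31 dimethyl (1-diazo-2-oxopropyl)phosphonate
Product: 32 C7 propargyl compound (C9≡C10–H)
Conditions: K2CO3, MeOH, 0 °C to rt
Reagents that add atoms: none
Why: Seyferth–Gilbert homologation with the Ohira–Bestmann reagent: methanolysis gives the diazomethylphosphonate anion, which converts the aldehyde to the terminal alkyne through a vinylidene carbene.

Step 19
Reactants: 32; 24 formaldehyde (as paraformaldehyde)
Product: 34 C7 buta-2,3-dienyl compound (allene C9=C10=C14), via propargylic amine 33 (not isolated)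
Conditions: CuI (0.5 equiv), dicyclohexylamine, 1,4-dioxane, reflux
Reagents that add atoms: none
Why: Crabbé homologation: a copper-mediated Mannich reaction of the alkyne with formaldehyde and the amine is followed by retro-imino-ene hydride transfer from the amine α-C–H, giving the terminal allene.

Step 20
Reactants: 34
Product: 35 lactol (C11 hemiacetal, both anomers)
Conditions: i-Bu2AlH (1.2 equiv), CH2Cl2, −78 °C
Reagents that add atoms: none
Why: Partial reduction: the lactone is far more electrophilic than the tertiary lactam, and the aluminium hemiacetal does not collapse at −78 °C.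

Step 21
Reactants: 35; 31 dimethyl (1-diazo-2-oxopropyl)phosphonate
Product: 36 C4-ethynyl compound with free C16–OH
Conditions: K2CO3, MeOH, rt
Reagents that add atoms: none
Why: The same Seyferth–Gilbert homologation acts on the hydroxy aldehyde in equilibrium with the lactol. C4 is quaternary, so nothing can epimerise, and the C16 hydroxyl is set free.

Step 22
Reactants: 36
Product: 37 C16 benzyl ether of 36
Conditions: 2-benzyloxy-1-methylpyridinium triflate, MgO, PhCF3, 85 °C
Reagents that add atoms: 2-benzyloxy-1-methylpyridinium triflate, C[n+]1ccccc1OCc1ccccc1.[O-]S(=O)(=O)C(F)(F)F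
Why: Benzyl transfer under neutral buffered conditions, chosen because strong base would isomerise the allene. A benzyl ether rather than the acetate is carried through the enolate chemistry still to come.

Step 23
Reactants: 37; 38 methyl diazoacetate
Product: 39 allene-yne: methyl but-3-ynoate whose C4 substituent is the lactam α-carbon (C1–C2–C12≡C11–C4), with the buta-2,3-dienyl group on C7
Conditions: CuI (5 mol%), MeCN, rt
Reagents that add atoms: none
Why: Copper-catalysed coupling of a terminal alkyne with a diazoacetate (copper acetylide plus copper carbene) gives the 3-alkynoate directly under neutral conditions; the product is used at once.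

Step 24
Reactants: 39; 40 carbon monoxide
Product: 41 4-alkylidenecyclopentenone fused to the cycloheptene (C13 ketone, C11=C12 bearing CH2CO2Me, exocyclic C9=C10)
Conditions: [Rh(CO)2Cl]2 (5 mol%), CO (1 atm), toluene, 90 °C
Reagents that add atoms: none
Why: The rhodium carbonyl chloride binds the C11≡C12 alkyne and the distal C10=C14 π-bond of the allene, and oxidative cyclisation gives a rhodacyclopentene in which C10–C11 has formed. CO then inserts and reductive elimination forms C12–C13 and C13–C14, releasing the dienone. This is the rhodium-catalysed allenic Pauson–Khand reaction, known to give bicyclo[5.3.0] dienones from allene-ynes with a four-atom tether. The cycloheptene closes in the oxidative cyclisation across the tether C4–C15–C7–C8, and the cyclopentenone closes in the carbonylative [2+2+1] sequence. No stereocentre is formed and every reacting carbon is sp or sp2, so C4, C7 and C15 are not at risk. The selectivity needed is distal over proximal allene double bond: monovalent rhodium favours the distal bond, and the proximal mode would give a more strained six-membered ring with an exocyclic allene carbon. The two arms are cis on the piperidinone, away from the nine-membered bridge, and the tether holds both quaternary carbons, which keeps the ends together. The allene terminus is CH2, so there is no allylic hydrogen for a competing Alder-ene cycloisomerisation.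

Step 25
Reactants: 41
Product: 43 C13 tosylhydrazone of the deconjugated ketone (C10=C11, C12–H as in 53), via deconjugated ketone 42 (not isolated)
Conditions: [(Ph3P)CuH]6 (0.4 equiv), H2O (2 equiv), THF, −40 to 0 °C; then TsNHNH2, MeOH, 0 °C to rt
Reagents that add atoms: p-toluenesulfonyl hydrazide, Cc1ccc(cc1)S(=O)(=O)NN
Why: Copper hydride adds 1,6 to C9, the unhindered terminus of the dienone (C11 is fully substituted), as cuprates do with 2,4-dienones. The dienolate is protonated kinetically at C12 on the face opposite the C3H2OTBS group, which gives the C10=C11 alkene and the C12 configuration that later lets C2 reach C3. The labile β,γ-unsaturated ketone is trapped at once as its tosylhydrazone.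

Step 26
Reactants: 43
Product: 45 C13-methylene compound (C3–OTBS, C16–OBn, C19–OTBS), via tosylhydrazine 44 (not isolated)
Conditions: catecholborane, CHCl3, 0 °C; then NaOAc·3H2O, 60 °C
Reagents that add atoms: none
Why: Tosylhydrazone reduction: catecholborane reduces C=N, and acetate-induced loss of sulfinate gives a diazene that extrudes N2 to leave the CH2 group. The diazene is not allylic, so the alkene cannot shift, and no C13 alcohol is formed that could lactonise onto C1.

Step 27
Reactants: 45
Product: 46 C3 primary alcohol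
Conditions: HF·pyridine, pyridine, THF, 0 °C
Reagents that add atoms: none
Why: Buffered HF·pyridine cleaves the primary silyl ether much faster than the secondary C19 silyl ether, which is flanked by the methyl-bearing C20.

Step 28
Reactants: 46
Product: 47 C3 aldehyde
Conditions: Dess–Martin periodinane, NaHCO3, CH2Cl2, rt
Reagents that add atoms: none
Why: Mild oxidation of a neopentyl primary alcohol; the aldehyde is non-enolisable.

Step 29
Reactants: 47
Product: 50 cyclopentene ester (C2=C3; cyclopentane ring closed), via aldol 48 (not isolated), via mesylate 49 (not isolated)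
Conditions: KN(SiMe3)2, THF, −78 °C; then MsCl, −78 to 0 °C; then DBU, rt
Reagents that add atoms: none
Why: Intramolecular aldol addition (5-exo-trig) of the ester enolate at C2 to the non-enolisable C3 aldehyde; only C2–H2 is acidic, and C2 and C3 lie on the same side of the C10=C11 plane. Mesylation and E1cB elimination erase both new stereocentres and give the conjugated ester.

Step 30
Reactants: 50
Product: 51 saturated ester with C2 as in 53 and free C16–OH (C19–OTBS)
Conditions: H2 (3 atm), Pd/C, EtOAc, rt
Reagents that add atoms: none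
Why: Heterogeneous hydrogenation adds H2 to the trisubstituted C2=C3 bond from the convex face (the side of C12–H and the lactam carbonyl, away from C13 and C15), which places the ester cis to C13. The same catalyst cleaves the C16 benzyl ether, and the tetrasubstituted C10=C11 bond is inert.

Step 31
Reactants: 51
Product: 52 C16 acetate (19-O-tert-butyldimethylsilyl ether of 53)
Conditions: Ac2O, pyridine, DMAP (cat.), CH2Cl2, rt
Reagents that add atoms: acetic anhydride, CC(=O)OC(C)=O
Why: Acylation of the only free hydroxyl; cold amine base does not epimerise C2.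

Step 32
Reactants: 52
Product: 53 target compound
Conditions: 48% aq. HF, MeCN, 0 °C to rt
Reagents that add atoms: none
Why: Acidic fluoride removes the secondary silyl ether without touching the acetate, the methyl ester or the C2 stereocentre.

## Compound list

1 | (S)-4-benzyl-3-propanoyl-1,3-thiazolidine-2-thione | CCC(=O)N1[C@@H](Cc2ccccc2)CSC1=S | starting material
2 | acrolein | C=CC=O | starting material
3 | (S)-4-benzyl-3-[(2S,3R)-3-hydroxy-2-methylpent-4-enoyl]-1,3-thiazolidine-2-thione | C=C[C@@H](O)[C@H](C)C(=O)N1[C@@H](Cc2ccccc2)CSC1=S | intermediate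
4 | (S)-4-benzyl-3-[(2S,3R)-3-(tert-butyldimethylsilyloxy)-2-methylpent-4-enoyl]-1,3-thiazolidine-2-thione | C=C[C@@H](O[Si](C)(C)C(C)(C)C)[C@H](C)C(=O)N1[C@@H](Cc2ccccc2)CSC1=S | intermediate
5 | (2S,3R)-3-(tert-butyldimethylsilyloxy)-2-methylpent-4-enal | C=C[C@@H](O[Si](C)(C)C(C)(C)C)[C@H](C)C=O | intermediate
6 | 4-(benzyloxy)butanoic acid | OC(=O)CCCOCc1ccccc1 | starting material
7 | (S)-4-benzyloxazolidin-2-one | O=C1N[C@@H](Cc2ccccc2)CO1 | starting material
8 | 4-(benzyloxy)butanoic pivalic anhydride | CC(C)(C)C(=O)OC(=O)CCCOCc1ccccc1 | intermediate (not isolated)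
9 | (S)-4-benzyl-3-[4-(benzyloxy)butanoyl]oxazolidin-2-one | O=C1OC[C@H](Cc2ccccc2)N1C(=O)CCCOCc3ccccc3 | intermediate
10 | benzyl N-(methoxymethyl)carbamate | COCNC(=O)OCc1ccccc1 | starting material
11 | (S)-4-benzyl-3-[(R)-4-(benzyloxy)-2-{[(benzyloxycarbonyl)amino]methyl}butanoyl]oxazolidin-2-one | O=C(OCc1ccccc1)NC[C@@H](CCOCc2ccccc2)C(=O)N3[C@@H](Cc4ccccc4)COC3=O | intermediate
12 | methyl (R)-4-(benzyloxy)-2-{[(benzyloxycarbonyl)amino]methyl}butanoate | O=C(OCc1ccccc1)NC[C@@H](CCOCc2ccccc2)C(=O)OC | intermediate
13 | methyl (R)-2-(aminomethyl)-4-(benzyloxy)butanoate | NC[C@@H](CCOCc1ccccc1)C(=O)OC | intermediate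
14 | imine of 5 with 13 [(2R,3R)-pentenylidene, (R)-butanoate] | C=C[C@@H](O[Si](C)(C)C(C)(C)C)[C@H](C)C=NC[C@@H](CCOCc1ccccc1)C(=O)OC | intermediate (not isolated)
15 | methyl (R)-4-(benzyloxy)-2-({[(2R,3R)-3-(tert-butyldimethylsilyloxy)-2-methylpent-4-en-1-yl]amino}methyl)butanoate | C=C[C@@H](O[Si](C)(C)C(C)(C)C)[C@H](C)CNC[C@@H](CCOCc1ccccc1)C(=O)OC | intermediate
16 | methyl 3-chloro-3-oxopropanoate | COC(=O)CC(Cl)=O | starting material
17 | N-(3-methoxy-3-oxopropanoyl) derivative of 15 | C=C[C@@H](O[Si](C)(C)C(C)(C)C)[C@H](C)CN(C[C@@H](CCOCc1ccccc1)C(=O)OC)C(=O)CC(=O)OC | intermediate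
18 | methyl (5R)-5-[2-(benzyloxy)ethyl]-4-hydroxy-2-oxo-1-[(2R,3R)-3-(tert-butyldimethylsilyloxy)-2-methylpent-4-en-1-yl]-1,2,5,6-tetrahydropyridine-3-carboxylate | COC(=O)C1=C(O)[C@H](CCOCc2ccccc2)CN(C[C@@H](C)[C@H](O[Si](C)(C)C(C)(C)C)C=C)C1=O | intermediate
19 | 4-trifluoromethanesulfonate of 18 | COC(=O)C1=C(OS(=O)(=O)C(F)(F)F)[C@H](CCOCc2ccccc2)CN(C[C@@H](C)[C@H](O[Si](C)(C)C(C)(C)C)C=C)C1=O | intermediate
20 | (tributylstannyl)methanol | CCCC[Sn](CCCC)(CCCC)CO | starting material
21 | 4-(hydroxymethyl) analogue of 19 (CH2OH in place of OTf) | COC(=O)C1=C(CO)[C@H](CCOCc2ccccc2)CN(C[C@@H](C)[C@H](O[Si](C)(C)C(C)(C)C)C=C)C1=O | intermediate (not isolated)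
22 | (7S)-7-[2-(benzyloxy)ethyl]-5-[(2R,3R)-3-(tert-butyldimethylsilyloxy)-2-methylpent-4-en-1-yl]-6,7-dihydrofuro[3,4-c]pyridine-3,4(1H,5H)-dione | O=C1OCC2=C1C(=O)N(C[C@@H](C)[C@H](O[Si](C)(C)C(C)(C)C)C=C)C[C@H]2CCOCc3ccccc3 | intermediate
23 | vinylmagnesium bromide | C=C[Mg]Br | starting material
24 | formaldehyde (formalin in step 13, paraformaldehyde in step 19) | C=O | starting material
25 | cis-fused lactone–lactam with vinyl on C15 and H on C4 (vinyl trans to the C7 side chain) | O=C3[C@H]1C(=O)N(C[C@@H](C)[C@H](O[Si](C)(C)C(C)(C)C)C=C)C[C@@H](CCOCc4ccccc4)[C@]1(CO3)C=C | intermediate (not isolated)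
26 | cis-fused lactone–lactam with vinyl on C15 and hydroxymethyl C3 on C4 (cis to vinyl) | O=C3[C@@]1(CO)C(=O)N(C[C@@H](C)[C@H](O[Si](C)(C)C(C)(C)C)C=C)C[C@@H](CCOCc4ccccc4)[C@]1(CO3)C=C | intermediate
27 | C3 tert-butyldimethylsilyl ether of 26 | O=C3[C@@]1(CO[Si](C)(C)C(C)(C)C)C(=O)N(C[C@@H](C)[C@H](O[Si](C)(C)C(C)(C)C)C=C)C[C@@H](CCOCc4ccccc4)[C@]1(CO3)C=C | intermediate
28 | bridged lactam–lactone, nine-membered ring closed as (Z)-C17=C18 (C3–OTBS, C9–OBn, C19–OTBS) | O=C3[C@@]1(CO[Si](C)(C)C(C)(C)C)C(=O)N2C[C@@H](CCOCc4ccccc4)[C@]1(CO3)/C=C\[C@@H](O[Si](C)(C)C(C)(C)C)[C@H](C)C2 | intermediate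
29 | saturated bridged lactam–lactone with C7 2-hydroxyethyl group | O=C3[C@@]1(CO[Si](C)(C)C(C)(C)C)C(=O)N2C[C@@H](CCO)[C@]1(CO3)CC[C@@H](O[Si](C)(C)C(C)(C)C)[C@H](C)C2 | intermediate
30 | C9 aldehyde (C7 2-oxoethyl group) | O=C3[C@@]1(CO[Si](C)(C)C(C)(C)C)C(=O)N2C[C@@H](CC=O)[C@]1(CO3)CC[C@@H](O[Si](C)(C)C(C)(C)C)[C@H](C)C2 | intermediate
31 | dimethyl (1-diazo-2-oxopropyl)phosphonate | COP(=O)(OC)C(=[N+]=[N-])C(C)=O | starting material
32 | C7 prop-2-ynyl lactam–lactone | O=C3[C@@]1(CO[Si](C)(C)C(C)(C)C)C(=O)N2C[C@@H](CC#C)[C@]1(CO3)CC[C@@H](O[Si](C)(C)C(C)(C)C)[C@H](C)C2 | intermediate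
33 | C7 4-(dicyclohexylamino)but-2-ynyl lactam–lactone | O=C3[C@@]1(CO[Si](C)(C)C(C)(C)C)C(=O)N2C[C@@H](CC#CCN(C4CCCCC4)C4CCCCC4)[C@]1(CO3)CC[C@@H](O[Si](C)(C)C(C)(C)C)[C@H](C)C2 | intermediate (not isolated)
34 | C7 buta-2,3-dienyl lactam–lactone | O=C3[C@@]1(CO[Si](C)(C)C(C)(C)C)C(=O)N2C[C@@H](CC=C=C)[C@]1(CO3)CC[C@@H](O[Si](C)(C)C(C)(C)C)[C@H](C)C2 | intermediate
35 | lactol of 34 (C11 hemiacetal, both anomers) | OC3[C@@]1(CO[Si](C)(C)C(C)(C)C)C(=O)N2C[C@@H](CC=C=C)[C@]1(CO3)CC[C@@H](O[Si](C)(C)C(C)(C)C)[C@H](C)C2 | intermediate
36 | bridged lactam with ethynyl and CH2OTBS on C4, CH2OH on C15, buta-2,3-dienyl on C7 | C#C[C@@]1(CO[Si](C)(C)C(C)(C)C)C(=O)N2C[C@@H](CC=C=C)[C@]1(CO)CC[C@@H](O[Si](C)(C)C(C)(C)C)[C@H](C)C2 | intermediate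
37 | C16 benzyl ether of 36 | C#C[C@@]1(CO[Si](C)(C)C(C)(C)C)C(=O)N2C[C@@H](CC=C=C)[C@]1(COCc3ccccc3)CC[C@@H](O[Si](C)(C)C(C)(C)C)[C@H](C)C2 | intermediate
38 | methyl diazoacetate | COC(=O)C=[N+]=[N-] | starting material
39 | allene-yne: bridged lactam with CH2CO2Me-substituted alkyne on C4 and allene on the C7 side chain | COC(=O)CC#C[C@@]1(CO[Si](C)(C)C(C)(C)C)C(=O)N2C[C@@H](CC=C=C)[C@]1(COCc3ccccc3)CC[C@@H](O[Si](C)(C)C(C)(C)C)[C@H](C)C2 | intermediate
40 | carbon monoxide | [C-]#[O+] | starting material
41 | 4-alkylidenecyclopentenone fused to the cycloheptene (C13 ketone) | CC(C)(C)[Si](C)(C)OC[C@@]12C(=O)N3C[C@@H](CC=C4C1=C(CC(=O)OC)C(=O)C4)[C@]2(COCc5ccccc5)CC[C@@H](O[Si](C)(C)C(C)(C)C)[C@H](C)C3 | intermediate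
42 | deconjugated ketone (C10=C11, C12–H, C13 ketone) | CC(C)(C)[Si](C)(C)OC[C@@]12C(=O)N3C[C@@H](CCC4=C1[C@@H](CC(=O)OC)C(=O)C4)[C@]2(COCc5ccccc5)CC[C@@H](O[Si](C)(C)C(C)(C)C)[C@H](C)C3 | intermediate (not isolated)
43 | C13 tosylhydrazone of 42 | CC(C)(C)[Si](C)(C)OC[C@@]12C(=O)N3C[C@@H](CCC4=C1[C@@H](CC(=O)OC)C(=NNS(=O)(=O)c6ccc(C)cc6)C4)[C@]2(COCc5ccccc5)CC[C@@H](O[Si](C)(C)C(C)(C)C)[C@H](C)C3 | intermediate
44 | C13 N′-tosylhydrazine (C13 epimers) | CC(C)(C)[Si](C)(C)OC[C@@]12C(=O)N3C[C@@H](CCC4=C1[C@@H](CC(=O)OC)C(NNS(=O)(=O)c6ccc(C)cc6)C4)[C@]2(COCc5ccccc5)CC[C@@H](O[Si](C)(C)C(C)(C)C)[C@H](C)C3 | intermediate (not isolated)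
45 | C13-methylene compound (C3–OTBS, C16–OBn, C19–OTBS) | CC(C)(C)[Si](C)(C)OC[C@@]12C(=O)N3C[C@@H](CCC4=C1[C@@H](CC(=O)OC)CC4)[C@]2(COCc5ccccc5)CC[C@@H](O[Si](C)(C)C(C)(C)C)[C@H](C)C3 | intermediate
46 | C3 primary alcohol | OC[C@@]12C(=O)N3C[C@@H](CCC4=C1[C@@H](CC(=O)OC)CC4)[C@]2(COCc5ccccc5)CC[C@@H](O[Si](C)(C)C(C)(C)C)[C@H](C)C3 | intermediate
47 | C3 aldehyde | O=C[C@@]12C(=O)N3C[C@@H](CCC4=C1[C@@H](CC(=O)OC)CC4)[C@]2(COCc5ccccc5)CC[C@@H](O[Si](C)(C)C(C)(C)C)[C@H](C)C3 | intermediate
48 | aldol: cyclopentane closed, C3–OH (C2 and C3 epimers) | COC(=O)C1C(O)[C@@]23C(=O)N4C[C@@H](CCC5=C2[C@@H]1CC5)[C@]3(COCc6ccccc6)CC[C@@H](O[Si](C)(C)C(C)(C)C)[C@H](C)C4 | intermediate (not isolated)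
49 | C3 mesylate of 48 | COC(=O)C1C(OS(C)(=O)=O)[C@@]23C(=O)N4C[C@@H](CCC5=C2[C@@H]1CC5)[C@]3(COCc6ccccc6)CC[C@@H](O[Si](C)(C)C(C)(C)C)[C@H](C)C4 | intermediate (not isolated)
50 | cyclopentene ester (C2=C3; C16–OBn, C19–OTBS) | COC(=O)C1=C[C@@]23C(=O)N4C[C@@H](CCC5=C2[C@@H]1CC5)[C@]3(COCc6ccccc6)CC[C@@H](O[Si](C)(C)C(C)(C)C)[C@H](C)C4 | intermediate
51 | saturated ester with free C16–OH (C19–OTBS) | COC(=O)[C@@H]1C[C@@]23C(=O)N4C[C@@H](CCC5=C2[C@@H]1CC5)[C@]3(CO)CC[C@@H](O[Si](C)(C)C(C)(C)C)[C@H](C)C4 | intermediate
52 | 19-O-tert-butyldimethylsilyl ether of the target | COC(=O)[C@@H]1C[C@@]23C(=O)N4C[C@@H](CCC5=C2[C@@H]1CC5)[C@]3(COC(C)=O)CC[C@@H](O[Si](C)(C)C(C)(C)C)[C@H](C)C4 | intermediate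
53 | CNP0296366.1 | COC(=O)[C@@H]1C[C@@]23C(=O)N4C[C@@H](CCC5=C2[C@@H]1CC5)[C@]3(COC(C)=O)CC[C@@H](O)[C@H](C)C4 | target

## Step count and risks

Total: 32 steps. Longest linear sequence: 29 steps (steps 4–7, then 8–32); the aldehyde branch (steps 1–3) joins at step 8.

**Step 24 (key step).** The most likely failure is slow oxidative cyclisation at C11, which is flanked by two quaternary carbons. The 3-alkynoate could then drift into the conjugated 2,3-dienoate under the warm conditions, feeding the catalyst a different π-system. The fallback moves the ester arm to after the cycloaddition.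
- From 37, silylation of the terminal alkyne (Zn(OTf)2, Et3N, Me3SiOTf) gives the trimethylsilyl alkyne F1.
- The same rhodium-catalysed cyclocarbonylation, for which silyl alkynes are reliable partners, gives the 12-silyl dienone F2.
- ICl exchanges silicon for iodine to give the 12-iodo dienone F3.
- Coupling of F3 with the Reformatsky reagent BrZnCH2CO2Me under zerovalent palladium (Pd(PPh3)4, THF) installs C2 and C1 and rejoins the route at 41.

**Step 13.** The risk is poor facial control in the hydroxymethylation: kinetic attack anti to the vinyl group would give the trans-fused epimer if retro-aldol equilibration is slower than expected. The fallback delivers C11 intramolecularly.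
- From 22 the conjugate addition is run without formaldehyde and adduct 25 is isolated.
- LiBH4 reduces only the lactone, giving the diol F4.
- TBSCl silylates the less hindered hydroxymethyl group on C4, giving the silyl ether F5.
- ClCO2Me and pyridine convert the C16 hydroxyl into the methyl carbonate F6.
- LiN(SiMe3)2 at −78 °C forms the lactam enolate, which can reach the carbonate only on the face carrying C16. The new lactone carbonyl is therefore cis to C16, and the route is rejoined at 27.

**Step 15.** The risk is oligomerisation by cross-metathesis. Both alkenes are hindered (a vinyl group on a quaternary carbon and an allylic silyl ether), and the lactam must reach a boat-like shape to close. The fallback removes the allylic silyl group.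
- From 26, HF·pyridine gives the diene diol F7, whose free allylic hydroxyl speeds loading of the ruthenium carbene at C18.
- Ring closure under the same dilution gives the bridged diol F8.
- TBSOTf and 2,6-lutidine silylate both hydroxyls, returning to the route at 28.

**Step 21.** The risk is loss of the formyl carbon by retro-Claisen-type cleavage with methoxide, or plain non-reaction, because the lactol must open to a neopentyl aldehyde between two quaternary carbons. The fallback avoids the protic basic medium.
- From 34, Me(MeO)NH·HCl and AlMe3 open the lactone to the Weinreb amide F9, with free C16–OH.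
- Benzylation as in step 22 gives the benzyl ether F10.
- i-Bu2AlH gives the discrete aldehyde F11.
- Lithiated trimethylsilyldiazomethane at −78 °C (Colvin rearrangement) converts it to the alkyne, rejoining at 37.

**Step 25.** The risk is loss of positional control: hydride delivery to C11 instead of C9, or return of the deconjugated ketone to conjugation with epimerisation at C12 before the hydrazone has formed. The fallback separates reduction from deconjugation.
- From 41, hydrogenation over Pd/C with pyridine (benzyl ether spared) saturates the exocyclic C9=C10 bond, giving the conjugated enone F12.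
- KOt-Bu in t-BuOH/THF forms the extended dienolate, and a cold AcOH quench protonates it at C12 (deconjugative protonation).
- This gives 42, which is taken into hydrazone formation as in step 25.

## Further compounds

F1 | step 24 | trimethylsilyl alkyne (C4–C≡C–SiMe3 analogue of 37) | C[Si](C)(C)C#C[C@@]1(CO[Si](C)(C)C(C)(C)C)C(=O)N2C[C@@H](CC=C=C)[C@]1(COCc3ccccc3)CC[C@@H](O[Si](C)(C)C(C)(C)C)[C@H](C)C2
F2 | step 24 | 12-trimethylsilyl dienone | CC(C)(C)[Si](C)(C)OC[C@@]12C(=O)N3C[C@@H](CC=C4C1=C([Si](C)(C)C)C(=O)C4)[C@]2(COCc5ccccc5)CC[C@@H](O[Si](C)(C)C(C)(C)C)[C@H](C)C3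
F3 | step 24 | 12-iodo dienone | CC(C)(C)[Si](C)(C)OC[C@@]12C(=O)N3C[C@@H](CC=C4C1=C(I)C(=O)C4)[C@]2(COCc5ccccc5)CC[C@@H](O[Si](C)(C)C(C)(C)C)[C@H](C)C3
F4 | step 13 | diol from lactone reduction of 25 (C4 epimers) | OCC1C(=O)N(C[C@@H](C)[C@H](O[Si](C)(C)C(C)(C)C)C=C)C[C@@H](CCOCc2ccccc2)[C@]1(CO)C=C
F5 | step 13 | mono-silyl ether of F4 (OTBS on the C4 hydroxymethyl) | CC(C)(C)[Si](C)(C)OCC1C(=O)N(C[C@@H](C)[C@H](O[Si](C)(C)C(C)(C)C)C=C)C[C@@H](CCOCc2ccccc2)[C@]1(CO)C=C
F6 | step 13 | C16 methyl carbonate of F5 | CC(C)(C)[Si](C)(C)OCC1C(=O)N(C[C@@H](C)[C@H](O[Si](C)(C)C(C)(C)C)C=C)C[C@@H](CCOCc2ccccc2)[C@]1(COC(=O)OC)C=C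
F7 | step 15 | diene diol (C3–OH, C19–OH) | O=C3[C@@]1(CO)C(=O)N(C[C@@H](C)[C@H](O)C=C)C[C@@H](CCOCc4ccccc4)[C@]1(CO3)C=C
F8 | step 15 | bridged (Z)-alkene diol | O=C3[C@@]1(CO)C(=O)N2C[C@@H](CCOCc4ccccc4)[C@]1(CO3)/C=C\[C@@H](O)[C@H](C)C2
F9 | step 21 | C11 Weinreb amide with free C16–OH | CON(C)C(=O)[C@@]1(CO[Si](C)(C)C(C)(C)C)C(=O)N2C[C@@H](CC=C=C)[C@]1(CO)CC[C@@H](O[Si](C)(C)C(C)(C)C)[C@H](C)C2
F10 | step 21 | C16 benzyl ether of F9 | CON(C)C(=O)[C@@]1(CO[Si](C)(C)C(C)(C)C)C(=O)N2C[C@@H](CC=C=C)[C@]1(COCc3ccccc3)CC[C@@H](O[Si](C)(C)C(C)(C)C)[C@H](C)C2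
F11 | step 21 | C11 aldehyde | O=C[C@@]1(CO[Si](C)(C)C(C)(C)C)C(=O)N2C[C@@H](CC=C=C)[C@]1(COCc3ccccc3)CC[C@@H](O[Si](C)(C)C(C)(C)C)[C@H](C)C2
F12 | step 25 | conjugated enone with saturated C9–C10 (C10 epimers) | CC(C)(C)[Si](C)(C)OC[C@@]12C(=O)N3C[C@@H](CCC4C1=C(CC(=O)OC)C(=O)C4)[C@]2(COCc5ccccc5)CC[C@@H](O[Si](C)(C)C(C)(C)C)[C@H](C)C3
A1 | alternative 1 | cis-carboxy vinyl cycloheptene with both quaternary carbons | OC(=O)[C@]1(CCCO[Si](C(C)C)(C(C)C)C(C)C)C2=C(CCC2)CC[C@H](CO[Si](C)(C)C(C)(C)C)[C@]1(COCc1ccc(OC)cc1)C=C
A2 | alternative 1 | eleven-membered allylic lactone (ring-trans alkene drawn; α-carbon undefined because it becomes sp2 in the ketene acetal) | O=C1OC/C=C(\COCc2ccc(OC)cc2)[C@@H](CO[Si](C)(C)C(C)(C)C)CCC3=C(CCC3)C1CCCO[Si](C(C)C)(C(C)C)C(C)C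
A3 | alternative 2 | tetracyclic lactam with conjugated diene | COC(=O)[C@@H]1C[C@@]23C(=O)N(C[C@@H](C)CO[Si](C)(C)C(C)(C)C)C[C@@H](C=CC4=C2[C@@H]1CC4)[C@]3(COC(C)=O)CCO[Si](c1ccccc1)(c1ccccc1)C(C)(C)C
A4 | alternative 2 | secondary amide on the carbocyclic cyclohepta-1,4-diene | COC(=O)[C@@H]1C[C@@]2(C(=O)NC[C@@H](C)CO[Si](C)(C)C(C)(C)C)C3=C(CC=C[C@]2(COC(C)=O)CCO[Si](c4ccccc4)(c4ccccc4)C(C)(C)C)CC[C@@H]31
A5 | alternative 3 | tricyclic 1,4-diene tert-butyl ester with the quaternary carbon | CC(C)(C)OC(=O)[C@@]12C=CCC3=C1[C@H](CCC3)[C@H](CO[Si](C)(C)C(C)(C)C)C2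
A6 | alternative 3 | tert-butyl tetrahydronaphthoate with the chloroalkyl side chain | CC(C)(C)OC(=O)c1cccc2c1[C@H](CCC2)[C@H](CO[Si](C)(C)C(C)(C)C)CCl
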